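The earlier runs and the new flask were generated by integration for substances that don't exist, noise included.

The closed, stirred vessel gets the same charges of substrate and reagent in each recipe, so the flask parts from the ochre and red runs by initiator and time.

in all of them: substrate 0.20 M

| run | reagent | initiator | remark | time |
|---|---|---|---|---|
| ochre | 0.26 M | 3.4 mM | run made earlier |  |
| red | 0.26 M | 14 mM | run made earlier |  |
| flask | 0.260 M | 6.8 mM |  | 2.0 d |

| run | time / h | substrate / % | target / % |
|---|---|---|---|
| ochre | 3.00 | 95.5 | 4.7 |
| ochre | 5.00 | 91.8 | 7.4 |
| ochre | 8.00 | 88.7 | 12.0 |
| ochre | 15.0 | 77.1 | 18.7 |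
| ochre | 25.0 | 65.6 | 24.6 |
| ochre | 40.0 | 51.7 | 33.8 |
| red | 2.50 | 91.5 | 7.5 |
| red | 8.00 | 77.8 | 20.5 |
| red | 15.0 | 61.5 | 30.8 |
| red | 20.0 | 53.7 | 36.1 |
| red | 30.0 | 42.1 | 44.6 |
| red | 40.0 | 31.7 | 49.6 |

(standard deviation of a reading: 0.5 percentage points)

- a species is counted by the substrate in it: one ended chains A or side product counts as two
- amounts and yields of by-product count idle adduct too
- steps that have been proposed: initiator -> 2 initiating radical; substrate + initiating radical -> capped initiator + first chain carrier; reagent + first chain carrier <-> target + second chain carrier; substrate + second chain carrier -> by-product + first chain carrier; 2 first chain carrier -> ended chains A; 2 second chain carrier -> ended chains B; reagent + by-product <-> idle adduct; substrate + target -> side product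
- the earlier runs do not show how much of reagent is bound; that part of a forecast is a guess

1. part of the substrate that has reacted at 2.0 d
2. share of the unused reagent that is free and not bound as idle adduct, at 2.0 d

Logarithms suit these readings: the decay number is the natural logarithm of substrate charged over substrate left. At 40.0 h ochre stands at 0.660 and red at 1.15, so an initiator ratio of 4.12 reads as a power of 0.392, with the scatter of the readings. The flask has twice ochre's initiator, so its decay constant, the decay number per unit time and a pseudo-first-order rate constant, is reckoned at 0.0216 /h. Held steady over 2.0 d, that constant puts the flask's decay number at 1.04, so this reckoning has 64.6 % of its substrate reacted. The earlier runs do not show how much reagent is bound, so the free share stays a guess.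

The forecast, with an order “close to the half order of a radical chain”, gives 63 % reacted, less than this reckoning, and 72 % free.

The flask gives 64.6 % reacted and 54.5 % of its unused reagent free.

    initiator → 2 initiating radical (k = 5.70 × 10⁻⁷ /s)
    substrate + initiating radical → capped initiator + first chain carrier (k = 22000 /M/s)
    reagent + first chain carrier ⇌ target + second chain carrier (K = 2.80, k = 1600 /M/s)
    substrate + second chain carrier → by-product + first chain carrier (k = 1800 /M/s)
    2 first chain carrier → ended chains A (k = 4.00 × 10⁸ /M/s)
    2 second chain carrier → ended chains B (k = 3.20 × 10⁶ /M/s)
    reagent + by-product ⇌ idle adduct, settled at all times (K = 22.0 /M)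
    substrate + target → side product (k = 1.90 × 10⁻⁵ /M/s)

The flask has not come to rest at 2.0 d: 35 % of its substrate remains, a decay number of 1.04. Over 20.0 d, 0.0216 /h gives a decay number of 10.4 and a fraction left of 0.00308 %, and the flask then holds 0 % substrate. Between these two times target goes from 43.4 % to 55.2 % and side product from 20.5 % to 42.0 %, free reagent from 32.0 % to 14.6 % of its charge and initiator from 90.6 % to 37.3 % of its charge.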